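## Structural features

The target is built from two tetrasubstituted benzene rings joined by a single ether oxygen (C6 of ring A to C1' of ring B) and carries two side chains; it has no other ring. Ring A is a benzoic acid whose carboxyl carbon C1 lies between C2 (methoxy) and C6 (ether oxygen); C3 carries the (S)-1-acetoxy-3-methylbutyl arm, and C4 and C5 are unsubstituted. Ring B has the ether oxygen at C1' between a free hydroxyl (C2') and an (E)-3-oxobut-1-enyl group (C6'), with a methyl group at C4'. The only stereocentre is the benzylic carbon on C3; it has no stereogenic neighbour and must be set by reagent control. It is also the most fragile site: the ortho methoxy and para aryloxy groups make its C–O bond prone to ionisation in acid, the acetate is lost to base or nucleophiles, the enone is a Michael acceptor, and the acid and phenol must be unmasked last under neutral conditions. The real difficulty is the ether oxygen, which sits between two ortho substituents on ring B and next to the carboxyl on ring A, so a late C–O coupling would be badly hindered; the contiguous C1, C2, C3 and C6 substitution of ring A adds to it. The key step uses two imprints in ring A: C1 (carboxyl) between the oxygenated C2 and C6 corresponds to a malonate-derived ketene acetal diene C5=C6(OAr)–C1(CO2R)=C2(OR)(OSi), and C3 (acyl) with C4 (H) corresponds to a terminal alkynyl ketone. Ring A can therefore be closed through C2–C3 and C4–C5 with the ring B oxygen already in place.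

## Logic of the disconnections

22 to 21: the two O–allyl bonds (carboxyl oxygen on C1, phenol oxygen on C2') are cut last. A neutral allyl transfer to zerovalent palladium is the one unmasking that leaves the acetate, the enone and the stereocentre alone. The gain is that acid and phenol travel masked by one kind of group through every earlier step. The forward step needs a scavenger that does not add to the enone.

21 to 20: the acetyl C–O bond. Acylation is placed after every acid treatment so that the ionisable benzylic acetate never meets acid. The forward step needs clean O-acylation of a hindered secondary alcohol without touching the enone.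

20 to 18 and 19: the C=C bond of the enone on C6'. A stabilised ylide reacts with an aldehyde only and gives the E alkene. The four-carbon enone arm is reduced to a formyl group. The forward step must tolerate the free alcohol and the esters.

18 to 17: the two acetal C–O bonds. The aldehyde has to stay masked through amide base, the cycloaddition and hydride reduction. The forward hydrolysis must be mild enough not to ionise the benzylic alcohol.

17 to 16: the C–H bond at the stereocentre. This turns the stereocentre into the aryl ketone that the ring synthesis delivers. The forward reduction must distinguish the aryl face from the isobutyl face.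

16 to 15: the O–CH3 bond at C2. The phenol is the direct product of aromatisation, so methylation is the only adjustment needed. The forward step must alkylate a chelated, flanked phenoxide.

15 to 10 and 12 (through 13 and 14): the ring bonds C2–C3 and C4–C5. Cutting here dissolves ring A into an open-chain diene that already carries ring B on oxygen and a seven-carbon ynone, so the crowded ether is never made by coupling two arenes. The forward step needs the CH2 terminus of the diene to meet the terminal carbon of the ynone, and it must run below the temperature at which 10 rearranges.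

12 to 11: the C=O bond is traced back to the carbinol. The forward step is an oxidation that must spare a volatile, electrophilic product.

10 to 9: the O–Si bond and the C–H bond of the methyl group. The diene is the trapped extended enolate of the alkylidene malonate. The forward step needs γ-deprotonation and O-silylation.

9 to 4 and 8: the vinylic C6–O bond. The hindered phenol is joined to an sp2 carbon that carries only a methyl group, by addition–elimination. The forward step needs a β-leaving group on the alkylidene malonate.

8 to 7, then to 5 and 6: the C–Cl bond, then the C1–C6 bond. The chloride comes from the enol of the acylmalonate, which is the C-acylation product of the malonate.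

4 to 3, to 2, to 1: the acetal, then the O–allyl bond, then the O–methyl bond. Starting from an aldehyde in which formyl group, ring methyl and both oxygens are already placed removes any regiochemical question on ring B. The forward sequence needs one selective mono-allylation of a catechol.

## Other disconnections considered

Alternative 1: The cuts are the C6–O bond of the diaryl ether and the C1–carboxyl bond; no ring is formed. In the forward sense fluoride (KF, 18-crown-6) would release the ring A aryne from (S)-1-[2-methoxy-4-(trifluoromethylsulfonyloxy)-3-(trimethylsilyl)phenyl]-3-methylbutyl acetate A1. The potassium salt of phenol 4 would add at C6, and the aryl anion at C1 would be trapped by carbon dioxide to give (S)-3-(1-acetoxy-3-methylbutyl)-6-[2-(allyloxy)-6-(1,3-dioxolan-2-yl)-4-methylphenoxy]-2-methoxybenzoic acid A2.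
- In its favour: it is the most convergent plan. The regiochemistry follows the usual behaviour of 3-alkoxyarynes (nucleophile meta to the methoxy group, anion ortho to it). The carboxyl group arrives free and the stereocentre arrives complete.
- Against it: the phenoxide of 4 is hindered and weakly nucleophilic. The short-lived aryl anion could take a proton before it meets carbon dioxide, or attack the acetate carbonyl of the neighbouring arm through a six-membered transition state. A1 is a 1,2,3,4-tetrasubstituted arene with four different groups and needs its own regiocontrolled synthesis. The acetate in A2 would also have to pass the acid hydrolysis of the dioxolane.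
- Comparison: it is the equal of the chosen plan on stereocontrol and the better on convergence and on operations after the key step (three against six). It is weaker mechanistically, because three components must be matched in one event, whereas the chosen plan closes the second bond intramolecularly. The overall step count would probably be similar once A1 is made.

Alternative 2: The cuts are C4'–C5' and C1'–C6' of ring B, which is grown on the ether oxygen. In the forward sense the potassium enolate of 1,1-dimethoxypropan-2-one A4 (formed with KN(SiMe3)2) would add to the methyl-bearing alkyne carbon of (S)-3-(1-acetoxy-3-methylbutyl)-2-methoxy-6-[(2-oxopent-3-yn-1-yl)oxy]benzoic acid A3. The aryloxy-bearing carbon would then close onto the new ketone, and dehydration with enolisation would give (S)-3-(1-acetoxy-3-methylbutyl)-6-[2-(dimethoxymethyl)-6-hydroxy-4-methylphenoxy]-2-methoxybenzoic acid A5.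
- In its favour: the ring B phenol emerges free, so no protecting group and no selective mono-allylation are needed. The ether oxygen is attached as a simple alkyl aryl ether, so hindered C–O coupling is avoided. Only acetal hydrolysis and olefination remain after the key step.
- Against it: a strongly basic enolate has to act in the presence of the benzylic acetate and the carboxylate, which invites acyl transfer and deacetylation. Ring closure requires enolisation at the less acidic aryloxymethyl carbon in competition with 1,2-addition and oligomerisation of the ynone. A3 still demands a fully differentiated ring A, so the regiochemical burden is moved, not removed.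
- Comparison: it is the equal of the chosen plan in avoiding the diaryl C–O coupling and the better in protecting-group economy on ring B and in end-game length. It is the weaker in functional-group compatibility of the key step and in the certainty of its ring closure. Total length is expected to be no shorter, because ring A must be built separately.

Alternative 3: The cuts are C1–C2 and C3–C4 of ring A. In the forward sense allyl 4-[2-(allyloxy)-6-(1,3-dioxolan-2-yl)-4-methylphenoxy]-2-oxo-2H-pyran-3-carboxylate A6 and (S)-tert-butyl[(1-methoxy-5-methylhex-1-yn-3-yl)oxy]dimethylsilane A7 would be heated in toluene. An inverse-demand (4+2) cycloaddition followed by loss of carbon dioxide would give allyl (S)-6-[2-(allyloxy)-6-(1,3-dioxolan-2-yl)-4-methylphenoxy]-3-[1-(tert-butyldimethylsilyloxy)-3-methylbutyl]-2-methoxybenzoate A8.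
- In its favour: the polarity of both partners points to the same regiochemistry. The methoxy group arrives in the cycloaddition, so no chelated phenol has to be methylated. The stereocentre is set earlier on a small alkynyl ketone, so no late asymmetric reduction of a complex ketone is needed. The conditions are neutral and the loss of carbon dioxide is irreversible.
- Against it: A6 is a 6-unsubstituted pyrone open to nucleophiles at C6, and its 4-aryloxy donor lowers its reactivity as an electron-poor diene. The temperature needed could then approach that of a Claisen rearrangement of the aryl allyl ether. A7 is an acid-labile alkynyl ether whose enantioselective preparation takes several steps.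
- Comparison: it is the better on stereochemical security and on avoiding the methylation, and the equal on how ring B is attached (addition–elimination at an sp2 carbon in both plans). It is the weaker on accessibility of both partners and probably longer overall. The number of steps after the key step is about the same (five against six).

Key step: step 9

Remarks on the design:
- Assumption: 2-hydroxy-3-methoxy-5-methylbenzaldehyde (1) is taken as a catalogue compound; its substitution pattern fixes the regiochemistry of ring B from the start.
- Diene 10, ynone 12 and salicylate 15 map onto the target atom by atom, so their skeletons stand unchanged.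
- The allyl groups are kept on purpose, because one neutral operation then frees acid and phenol at the end. The weak point of 10 is a possible [3,3] shift of the allyl silyl ketene acetal. It is answered by making 10 at −78 °C, never storing it, and holding the cycloaddition at or below 40 °C.
- After the key step the acetal is hydrolysed and the enone is made before acetylation, so the benzylic acetate never meets acid.
- Salts and conjugate bases formed between two reagent additions (phenoxides, the lithium dienolate of 9, borate esters before work-up) are treated as forms of the numbered compound.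

## Route

Step 1
Reactants: 1 2-hydroxy-3-methoxy-5-methylbenzaldehyde
Product: 2 2,3-dihydroxy-5-methylbenzaldehyde
Conditions: BBr3 (1.5 equiv), CH2Cl2, −78 → 0 °C; then H2O
Reagents that add atoms: none
Why: Lewis-acid cleavage of an aryl methyl ether (BBr3 demethylation); the aldehyde and the ring methyl group are inert, and the catechol aldehyde should result.

Step 2
Reactants: 2 2,3-dihydroxy-5-methylbenzaldehyde
Product: 3 3-(allyloxy)-2-hydroxy-5-methylbenzaldehyde
Conditions: NaH (2.2 equiv), DMSO, 20 °C; allyl bromide (1.0 equiv), 20 °C; aq. HCl work-up
Reagents that add atoms: allyl bromide, C=CCBr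
Why: Williamson etherification of the catechol dianion; the 2-oxide is conjugated with and chelated to the formyl group, so the 3-oxide is the more nucleophilic and should take the single equivalent of halide, placing the allyl group on the oxygen meta to the ring methyl.

Step 3
Reactants: 3 3-(allyloxy)-2-hydroxy-5-methylbenzaldehyde
Product: 4 2-(allyloxy)-6-(1,3-dioxolan-2-yl)-4-methylphenol
Conditions: ethylene glycol (3 equiv), TsOH·H2O (2 mol %), toluene, reflux, Dean–Stark; Et3N quench
Reagents that add atoms: ethane-1,2-diol, OCCO
Why: Acid-catalysed acetalisation with azeotropic removal of water; the aldehyde must be masked before the phenoxide and lithium amide steps, because the acidic methyl group of 9 would otherwise condense with it.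

Step 4
Reactants: 5 diallyl malonate; 6 acetyl chloride
Product: 7 diallyl 2-acetylmalonate
Conditions: MgCl2 (1.0 equiv), Et3N (2.0 equiv), MeCN, 0 → 20 °C; aq. HCl
Reagents that add atoms: none
Why: Magnesium-mediated C-acylation of a malonate under soft enolisation; chelation holds the product as its enolate and should prevent a second acylation.

Step 5
Reactants: 7 diallyl 2-acetylmalonate
Product: 8 diallyl 2-(1-chloroethylidene)malonate
Conditions: POCl3 (4 equiv), Bu3N (1.0 equiv), 90 °C; then ice-water
Reagents that add atoms: phosphoryl chloride, O=P(Cl)(Cl)Cl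
Why: Conversion of the enol of an acylmalonate into the vinylogous acid chloride through its dichlorophosphate, followed by addition–elimination of chloride; allyl esters tolerate these anhydrous conditions.

Step 6
Reactants: 4 2-(allyloxy)-6-(1,3-dioxolan-2-yl)-4-methylphenol; 8 diallyl 2-(1-chloroethylidene)malonate
Product: 9 diallyl 2-{1-[2-(allyloxy)-6-(1,3-dioxolan-2-yl)-4-methylphenoxy]ethylidene}malonate
Conditions: K2CO3 (1.5 equiv), DMF, 20 → 50 °C
Reagents that add atoms: none
Why: Nucleophilic vinylic substitution (addition–elimination) of the phenoxide on the doubly activated β-chloroalkylidene malonate; the hindered C6–O bond is made at an sp2 carbon flanked only by a methyl group, and the two identical esters leave no alkene isomers.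

Step 7
Reactants: 9 diallyl 2-{1-[2-(allyloxy)-6-(1,3-dioxolan-2-yl)-4-methylphenoxy]ethylidene}malonate
Product: 10 allyl 3-(allyloxy)-2-{1-[2-(allyloxy)-6-(1,3-dioxolan-2-yl)-4-methylphenoxy]vinyl}-3-[(trimethylsilyl)oxy]acrylate
Conditions: LiN(i-Pr)2 (1.1 equiv), THF, −78 °C; Me3SiCl (1.3 equiv), −78 → 0 °C; pentane, filtration under argon, used at once
Reagents that add atoms: chlorotrimethylsilane, C[Si](C)(C)Cl
Why: γ-Deprotonation of the alkylidene malonate to the extended enolate and O-silylation to the vinylketene silyl acetal; the diene is kept at or below 0 °C because an allyl silyl ketene acetal can rearrange by a [3,3] shift when warmed.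

Step 8
Reactants: 11 5-methylhex-1-yn-3-ol (racemic)
Product: 12 5-methylhex-1-yn-3-one
Conditions: Dess–Martin periodinane (1,1,1-triacetoxy-1,1-dihydro-1,2-benziodoxol-3(1H)-one, 1.2 equiv), NaHCO3, CH2Cl2, 0 → 20 °C; exchanged into toluene without evaporation to dryness
Reagents that add atoms: none
Why: Oxidation of a propargylic alcohol to the alkynyl ketone with a hypervalent iodine reagent; the buffered, non-aqueous conditions avoid hydration of, or conjugate addition to, the volatile ynone.

Step 9
Reactants: 10 allyl 3-(allyloxy)-2-{1-[2-(allyloxy)-6-(1,3-dioxolan-2-yl)-4-methylphenoxy]vinyl}-3-[(trimethylsilyl)oxy]acrylate; 12 5-methylhex-1-yn-3-one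
Product: 15 allyl 6-[2-(allyloxy)-6-(1,3-dioxolan-2-yl)-4-methylphenoxy]-2-hydroxy-3-(3-methylbutanoyl)benzoate, via cyclohexa-1,4-diene cycloadduct 13 (not isolated), via aryl trimethylsilyl ether 14 (not isolated)
Conditions: 12 (1.5 equiv), toluene (1 M), 0 → 40 °C, dark; then SiO2, wet CH2Cl2, 20 °C
Reagents that add atoms: none
Why: Diels–Alder benzannulation of a 1-alkoxy-1-silyloxy diene (vinylketene acetal) with an alkynyl ketone, the known route to salicylates, applied here to a 2-carboalkoxy-3-aryloxy diene. The two oxygens on C2 and the aryloxy group on C6 both raise the HOMO coefficient at the CH2 terminus C5, and the ynone has its largest LUMO coefficient at its terminal carbon C4, so C4–C5 should form first and C2–C3 should close either in the same asynchronous (4+2) event or as Michael addition followed by attack of the allenolate carbon on the acetal carbon; both paths lead to the same cyclohexa-1,4-diene 13. Ring A thus closes as a six-membered carbocycle by (4+2) cycloaddition across the s-cis diene, which in the stepwise limit is a 6-exo-trig closure onto C2. The ketal carbon C2 of 13 is the only new sp3 centre, and it is erased when the doubly allylic C5–H and the allyloxy group leave as allyl alcohol to give 14; silica then cleaves the O–Si bond, and phenol 15 is held by hydrogen bonds to both carbonyl groups, so no stereocentre is created. The selectivities needed are the regiochemistry (acyl group on C3 next to C2–OH), secured by the matched polarity of the partners, and chemoselectivity over the [3,3] shift of the allyl ketene acetal, secured by the temperature ceiling. No acid or Lewis acid is present, so the dioxolane and the enol ether oxygen to ring B should remain untouched.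

Step 10
Reactants: 15 allyl 6-[2-(allyloxy)-6-(1,3-dioxolan-2-yl)-4-methylphenoxy]-2-hydroxy-3-(3-methylbutanoyl)benzoate
Product: 16 allyl 6-[2-(allyloxy)-6-(1,3-dioxolan-2-yl)-4-methylphenoxy]-2-methoxy-3-(3-methylbutanoyl)benzoate
Conditions: MeI (3 equiv), K2CO3 (2 equiv), DMF, 40 °C
Reagents that add atoms: iodomethane, CI
Why: Williamson O-methylation; the phenol between two carbonyl groups is acidic enough for carbonate, the polar solvent breaks the chelate, and the ketone α-carbon is not deprotonated. Removing the free phenol also prevents chelation in the following reduction.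

Step 11
Reactants: 16 allyl 6-[2-(allyloxy)-6-(1,3-dioxolan-2-yl)-4-methylphenoxy]-2-methoxy-3-(3-methylbutanoyl)benzoate
Product: 17 allyl (S)-6-[2-(allyloxy)-6-(1,3-dioxolan-2-yl)-4-methylphenoxy]-3-(1-hydroxy-3-methylbutyl)-2-methoxybenzoate
Conditions: (R)-tetrahydro-1-methyl-3,3-diphenyl-1H,3H-pyrrolo[1,2-c][1,3,2]oxazaborole (0.2 equiv), catecholborane (1.8 equiv), toluene, −78 → −40 °C; MeOH, then aq. Na2CO3 wash
Reagents that add atoms: none
Why: Corey–Bakshi–Shibata reduction; the ketone binds the catalyst boron with the aryl group as the large and the isobutyl group as the small substituent, and the R catalyst, which gives (S)-1-arylalkanols, should deliver hydride to the face that leads to the S alcohol. Catecholborane at low temperature leaves the allyl groups, the ester and the acetal alone.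

Step 12
Reactants: 17 allyl (S)-6-[2-(allyloxy)-6-(1,3-dioxolan-2-yl)-4-methylphenoxy]-3-(1-hydroxy-3-methylbutyl)-2-methoxybenzoate
Product: 18 allyl (S)-6-[2-(allyloxy)-6-formyl-4-methylphenoxy]-3-(1-hydroxy-3-methylbutyl)-2-methoxybenzoate
Conditions: pyridinium p-toluenesulfonate (0.2 equiv), acetone–H2O (10:1), 20 → 40 °C
Reagents that add atoms: water, O
Why: Acid-catalysed hydrolysis (transacetalisation) of an electron-rich aryl dioxolane, which is far more labile than the benzylic C–O bond under this weak acid; it is done at the alcohol stage so that the more ionisable acetate is never exposed to acid.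

Step 13
Reactants: 18 allyl (S)-6-[2-(allyloxy)-6-formyl-4-methylphenoxy]-3-(1-hydroxy-3-methylbutyl)-2-methoxybenzoate; 19 1-(triphenylphosphoranylidene)propan-2-one
Product: 20 allyl (S)-6-{2-(allyloxy)-4-methyl-6-[(E)-3-oxobut-1-en-1-yl]phenoxy}-3-(1-hydroxy-3-methylbutyl)-2-methoxybenzoate
Conditions: 19 (1.5 equiv), toluene, 80 °C
Reagents that add atoms: none
Why: Wittig olefination with a stabilised ylide, which reacts only with the aldehyde and should give the E enone, as such ylides do; the free alcohol and the esters are spectators.

Step 14
Reactants: 20 allyl (S)-6-{2-(allyloxy)-4-methyl-6-[(E)-3-oxobut-1-en-1-yl]phenoxy}-3-(1-hydroxy-3-methylbutyl)-2-methoxybenzoate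
Product: 21 allyl (S)-3-(1-acetoxy-3-methylbutyl)-6-{2-(allyloxy)-4-methyl-6-[(E)-3-oxobut-1-en-1-yl]phenoxy}-2-methoxybenzoate
Conditions: Ac2O (2 equiv), pyridine (4 equiv), 4-(dimethylamino)pyridine (0.1 equiv), CH2Cl2, 0 → 20 °C
Reagents that add atoms: acetic anhydride, CC(=O)OC(C)=O
Why: Nucleophile-catalysed O-acylation; only the O–H bond reacts, so the configuration at the benzylic carbon is retained.

Step 15
Reactants: 21 allyl (S)-3-(1-acetoxy-3-methylbutyl)-6-{2-(allyloxy)-4-methyl-6-[(E)-3-oxobut-1-en-1-yl]phenoxy}-2-methoxybenzoate
Product: 22 (S)-3-(1-acetoxy-3-methylbutyl)-6-{2-hydroxy-4-methyl-6-[(E)-3-oxobut-1-en-1-yl]phenoxy}-2-methoxybenzoic acid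
Conditions: Pd(PPh3)4 (5 mol %), N-methylaniline (6 equiv), THF, 20 °C, dark
Reagents that add atoms: none
Why: Tsuji–Trost deallylation; zerovalent palladium ionises the allyl ester and the aryl allyl ether to π-allyl complexes that the weakly basic aniline traps, which should free the acid and the phenol in one neutral operation that spares the acetate, the enone and the stereocentre.

## Compound list

1 | 2-hydroxy-3-methoxy-5-methylbenzaldehyde | COc1cc(C)cc(C=O)c1O | starting material
2 | 2,3-dihydroxy-5-methylbenzaldehyde | Cc1cc(O)c(O)c(C=O)c1 | intermediate
3 | 3-(allyloxy)-2-hydroxy-5-methylbenzaldehyde | C=CCOc1cc(C)cc(C=O)c1O | intermediate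
4 | 2-(allyloxy)-6-(1,3-dioxolan-2-yl)-4-methylphenol | C=CCOc1cc(C)cc(C2OCCO2)c1O | intermediate
5 | diallyl malonate | C=CCOC(=O)CC(=O)OCC=C | starting material
6 | acetyl chloride | CC(Cl)=O | starting material
7 | diallyl 2-acetylmalonate | C=CCOC(=O)C(C(C)=O)C(=O)OCC=C | intermediate
8 | diallyl 2-(1-chloroethylidene)malonate | C=CCOC(=O)C(=C(C)Cl)C(=O)OCC=C | intermediate
9 | diallyl 2-{1-[2-(allyloxy)-6-(1,3-dioxolan-2-yl)-4-methylphenoxy]ethylidene}malonate | C=CCOC(=O)C(=C(C)Oc1c(OCC=C)cc(C)cc1C1OCCO1)C(=O)OCC=C | intermediate
10 | allyl 3-(allyloxy)-2-{1-[2-(allyloxy)-6-(1,3-dioxolan-2-yl)-4-methylphenoxy]vinyl}-3-[(trimethylsilyl)oxy]acrylate (ketene acetal geometry immaterial) | C=C(Oc1c(OCC=C)cc(C)cc1C1OCCO1)C(C(=O)OCC=C)=C(OCC=C)O[Si](C)(C)C | intermediate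
11 | 5-methylhex-1-yn-3-ol (racemic) | C#CC(O)CC(C)C | starting material
12 | 5-methylhex-1-yn-3-one | C#CC(=O)CC(C)C | intermediate
13 | allyl 6-(allyloxy)-2-[2-(allyloxy)-6-(1,3-dioxolan-2-yl)-4-methylphenoxy]-5-(3-methylbutanoyl)-6-[(trimethylsilyl)oxy]cyclohexa-1,4-diene-1-carboxylate (racemic at the ketal carbon, not isolated) | C=CCOC(=O)C1=C(Oc2c(OCC=C)cc(C)cc2C2OCCO2)CC=C(C(=O)CC(C)C)C1(OCC=C)O[Si](C)(C)C | intermediate
14 | allyl 6-[2-(allyloxy)-6-(1,3-dioxolan-2-yl)-4-methylphenoxy]-3-(3-methylbutanoyl)-2-[(trimethylsilyl)oxy]benzoate (not isolated) | C=CCOC(=O)c1c(O[Si](C)(C)C)c(C(=O)CC(C)C)ccc1Oc1c(OCC=C)cc(C)cc1C1OCCO1 | intermediate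
15 | allyl 6-[2-(allyloxy)-6-(1,3-dioxolan-2-yl)-4-methylphenoxy]-2-hydroxy-3-(3-methylbutanoyl)benzoate | C=CCOC(=O)c1c(O)c(C(=O)CC(C)C)ccc1Oc1c(OCC=C)cc(C)cc1C1OCCO1 | intermediate
16 | allyl 6-[2-(allyloxy)-6-(1,3-dioxolan-2-yl)-4-methylphenoxy]-2-methoxy-3-(3-methylbutanoyl)benzoate | C=CCOC(=O)c1c(OC)c(C(=O)CC(C)C)ccc1Oc1c(OCC=C)cc(C)cc1C1OCCO1 | intermediate
17 | allyl (S)-6-[2-(allyloxy)-6-(1,3-dioxolan-2-yl)-4-methylphenoxy]-3-(1-hydroxy-3-methylbutyl)-2-methoxybenzoate | C=CCOC(=O)c1c(OC)c([C@H](CC(C)C)O)ccc1Oc1c(OCC=C)cc(C)cc1C1OCCO1 | intermediate
18 | allyl (S)-6-[2-(allyloxy)-6-formyl-4-methylphenoxy]-3-(1-hydroxy-3-methylbutyl)-2-methoxybenzoate | C=CCOC(=O)c1c(OC)c([C@H](CC(C)C)O)ccc1Oc1c(OCC=C)cc(C)cc1C=O | intermediate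
19 | 1-(triphenylphosphoranylidene)propan-2-one | CC(=O)C=P(c1ccccc1)(c1ccccc1)c1ccccc1 | starting material
20 | allyl (S)-6-{2-(allyloxy)-4-methyl-6-[(E)-3-oxobut-1-en-1-yl]phenoxy}-3-(1-hydroxy-3-methylbutyl)-2-methoxybenzoate | C=CCOC(=O)c1c(OC)c([C@H](CC(C)C)O)ccc1Oc1c(OCC=C)cc(C)cc1/C=C/C(C)=O | intermediate
21 | allyl (S)-3-(1-acetoxy-3-methylbutyl)-6-{2-(allyloxy)-4-methyl-6-[(E)-3-oxobut-1-en-1-yl]phenoxy}-2-methoxybenzoate | C=CCOC(=O)c1c(OC)c([C@H](CC(C)C)OC(C)=O)ccc1Oc1c(OCC=C)cc(C)cc1/C=C/C(C)=O | intermediate
22 | (S)-3-(1-acetoxy-3-methylbutyl)-6-{2-hydroxy-4-methyl-6-[(E)-3-oxobut-1-en-1-yl]phenoxy}-2-methoxybenzoic acid | COc1c([C@H](CC(C)C)OC(C)=O)ccc(Oc2c(O)cc(C)cc2/C=C/C(C)=O)c1C(=O)O | target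

## Step count and least certain steps

Total: 15 steps. Longest linear sequence: 12 steps (from 1 to 22 through steps 1, 2, 3, 6, 7, 9, 10, 11, 12, 13, 14 and 15). Steps 4 and 5 (malonate branch) and step 8 (ynone) are side branches.

**Step 9 (key step).**
- What may go wrong: the ester on C1 lowers the nucleophilicity of the diene, so the cycloaddition may be too slow below 40 °C. At higher temperature the allyl silyl ketene acetal could rearrange by a [3,3] shift, or the diene could lose its silyl group and revert to 9. Bond formation could also stop after the first C–C bond without ring closure.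
- Fallback (sets out from 4, returns at 16): the ether bond is made by nucleophilic aromatic substitution and ring A is taken from an arene.
  - Purchased 4-fluoro-2-methoxybenzaldehyde and isobutylmagnesium bromide (THF, 0 °C) should give 1-(4-fluoro-2-methoxyphenyl)-3-methylbutan-1-ol F1.
  - n-BuLi (2.2 equiv, THF, −78 °C) should form the alkoxide and lithiate the carbon between fluorine and methoxy; carbon dioxide should then give 6-fluoro-3-(1-hydroxy-3-methylbutyl)-2-methoxybenzoic acid F2.
  - Allyl bromide with KHCO3 in DMF should give allyl 6-fluoro-3-(1-hydroxy-3-methylbutyl)-2-methoxybenzoate F3.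
  - Dess–Martin oxidation should give allyl 6-fluoro-2-methoxy-3-(3-methylbutanoyl)benzoate F4, whose fluorine is para to the ketone and ortho to the ester.
  - Phenol 4 with Cs2CO3 in DMSO at 60 °C should displace the fluoride to give 16.

**Step 7.**
- What may go wrong: incomplete γ-deprotonation, silylation on carbon instead of oxygen, hydrolysis during the solvent change, or [3,3] rearrangement if the solution warms.
- Fallback (sets out from 9 and 12, returns at 15): an anionic annulation that needs no silyl diene.
  - 12 with LiCl in acetic acid should give (Z)-1-chloro-5-methylhex-1-en-3-one F5.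
  - The lithium dienolate of 9 (LiN(SiMe3)2, THF, −78 °C) should displace the vinylic chloride of F5 through its CH2 terminus to give diallyl 2-{(3E)-1-[2-(allyloxy)-6-(1,3-dioxolan-2-yl)-4-methylphenoxy]-7-methyl-5-oxooct-3-en-1-ylidene}malonate F6.
  - A further equivalent of base should close ring A by Dieckmann-type acylation of the dienolate carbon next to the ketone, with loss of allyl alcohol, and tautomerisation should give 15.

**Step 11.**
- What may go wrong: poor facial selectivity, because the ortho-methoxy aryl group is twisted and the many Lewis-basic sites (ester, acetal, ethers) may bind borane and open an uncatalysed background reduction.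
- Fallback (sets out from 16, returns at 17): resolution in place of asymmetric reduction.
  - NaBH4 (MeOH, 0 °C) should give the racemic alcohol allyl 6-[2-(allyloxy)-6-(1,3-dioxolan-2-yl)-4-methylphenoxy]-3-(1-hydroxy-3-methylbutyl)-2-methoxybenzoate F7.
  - Acylative kinetic resolution with isobutyric anhydride and the enantiomer of 2-phenyl-2,3-dihydrobenzo[d]imidazo[2,1-b]thiazole that acylates the R alcohol faster should convert the R enantiomer into allyl (R)-6-[2-(allyloxy)-6-(1,3-dioxolan-2-yl)-4-methylphenoxy]-2-methoxy-3-[3-methyl-1-(2-methylpropanoyloxy)butyl]benzoate F8 and leave 17, separable by chromatography.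

**Step 15.**
- What may go wrong: ionisation of the aryl allyl ether is slower than that of the ester, so prolonged exposure could lead to conjugate addition of the scavenger to the enone, re-allylation of the product, or loss of the acetate.
- Fallback (sets out from 18, returns at 22): the order is changed so that the palladium step never meets the enone.
  - 18 is acetylated (Ac2O, pyridine, 4-(dimethylamino)pyridine) to allyl (S)-3-(1-acetoxy-3-methylbutyl)-6-[2-(allyloxy)-6-formyl-4-methylphenoxy]-2-methoxybenzoate F9.
  - Pd(PPh3)4 and N-methylaniline should remove both allyl groups to give (S)-3-(1-acetoxy-3-methylbutyl)-6-(2-formyl-6-hydroxy-4-methylphenoxy)-2-methoxybenzoic acid F10.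
  - Ylide 19 (3 equiv, toluene, 40 °C) should olefinate the aldehyde as the last step to give 22; the stabilised ylide tolerates the free acid and phenol when used in excess.

## Further compounds

F1 | step 9 | 1-(4-fluoro-2-methoxyphenyl)-3-methylbutan-1-ol (racemic) | COc1cc(F)ccc1C(O)CC(C)C
F2 | step 9 | 6-fluoro-3-(1-hydroxy-3-methylbutyl)-2-methoxybenzoic acid (racemic) | COc1c(C(O)CC(C)C)ccc(F)c1C(=O)O
F3 | step 9 | allyl 6-fluoro-3-(1-hydroxy-3-methylbutyl)-2-methoxybenzoate (racemic) | COc1c(C(O)CC(C)C)ccc(F)c1C(=O)OCC=C
F4 | step 9 | allyl 6-fluoro-2-methoxy-3-(3-methylbutanoyl)benzoate | COc1c(C(=O)CC(C)C)ccc(F)c1C(=O)OCC=C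
F5 | step 7 | (Z)-1-chloro-5-methylhex-1-en-3-one | Cl/C=C\C(=O)CC(C)C
F6 | step 7 | diallyl 2-{(3E)-1-[2-(allyloxy)-6-(1,3-dioxolan-2-yl)-4-methylphenoxy]-7-methyl-5-oxooct-3-en-1-ylidene}malonate | C=CCOC(=O)C(C(=O)OCC=C)=C(Oc1c(OCC=C)cc(C)cc1C1OCCO1)C/C=C/C(=O)CC(C)C
F7 | step 11 | allyl 6-[2-(allyloxy)-6-(1,3-dioxolan-2-yl)-4-methylphenoxy]-3-(1-hydroxy-3-methylbutyl)-2-methoxybenzoate (racemic) | C=CCOC(=O)c1c(OC)c(C(O)CC(C)C)ccc1Oc1c(OCC=C)cc(C)cc1C1OCCO1
F8 | step 11 | allyl (R)-6-[2-(allyloxy)-6-(1,3-dioxolan-2-yl)-4-methylphenoxy]-2-methoxy-3-[3-methyl-1-(2-methylpropanoyloxy)butyl]benzoate | C=CCOC(=O)c1c(OC)c([C@@H](CC(C)C)OC(=O)C(C)C)ccc1Oc1c(OCC=C)cc(C)cc1C1OCCO1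
F9 | step 15 | allyl (S)-3-(1-acetoxy-3-methylbutyl)-6-[2-(allyloxy)-6-formyl-4-methylphenoxy]-2-methoxybenzoate | C=CCOC(=O)c1c(OC)c([C@H](CC(C)C)OC(C)=O)ccc1Oc1c(OCC=C)cc(C)cc1C=O
F10 | step 15 | (S)-3-(1-acetoxy-3-methylbutyl)-6-(2-formyl-6-hydroxy-4-methylphenoxy)-2-methoxybenzoic acid | COc1c([C@H](CC(C)C)OC(C)=O)ccc(Oc2c(O)cc(C)cc2C=O)c1C(=O)O
A1 | alternative 1 | (S)-1-[2-methoxy-4-(trifluoromethylsulfonyloxy)-3-(trimethylsilyl)phenyl]-3-methylbutyl acetate | COc1c([C@H](CC(C)C)OC(C)=O)ccc(OS(=O)(=O)C(F)(F)F)c1[Si](C)(C)C
A2 | alternative 1 | (S)-3-(1-acetoxy-3-methylbutyl)-6-[2-(allyloxy)-6-(1,3-dioxolan-2-yl)-4-methylphenoxy]-2-methoxybenzoic acid | O=C(O)c1c(OC)c([C@H](CC(C)C)OC(C)=O)ccc1Oc1c(OCC=C)cc(C)cc1C1OCCO1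
A3 | alternative 2 | (S)-3-(1-acetoxy-3-methylbutyl)-2-methoxy-6-[(2-oxopent-3-yn-1-yl)oxy]benzoic acid | COc1c([C@H](CC(C)C)OC(C)=O)ccc(OCC(=O)C#CC)c1C(=O)O
A4 | alternative 2 | 1,1-dimethoxypropan-2-one | CC(=O)C(OC)OC
A5 | alternative 2 | (S)-3-(1-acetoxy-3-methylbutyl)-6-[2-(dimethoxymethyl)-6-hydroxy-4-methylphenoxy]-2-methoxybenzoic acid | COc1c([C@H](CC(C)C)OC(C)=O)ccc(Oc2c(O)cc(C)cc2C(OC)OC)c1C(=O)O
A6 | alternative 3 | allyl 4-[2-(allyloxy)-6-(1,3-dioxolan-2-yl)-4-methylphenoxy]-2-oxo-2H-pyran-3-carboxylate | C=CCOC(=O)C1=C(Oc2c(OCC=C)cc(C)cc2C2OCCO2)C=COC1=O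
A7 | alternative 3 | (S)-tert-butyl[(1-methoxy-5-methylhex-1-yn-3-yl)oxy]dimethylsilane | COC#C[C@H](CC(C)C)O[Si](C)(C)C(C)(C)C
A8 | alternative 3 | allyl (S)-6-[2-(allyloxy)-6-(1,3-dioxolan-2-yl)-4-methylphenoxy]-3-[1-(tert-butyldimethylsilyloxy)-3-methylbutyl]-2-methoxybenzoate | C=CCOC(=O)c1c(OC)c([C@H](CC(C)C)O[Si](C)(C)C(C)(C)C)ccc1Oc1c(OCC=C)cc(C)cc1C1OCCO1
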